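I began from a logarithm.

1. order of the set-ups by the amount of open intermediate at the outlet or at the end, in percent of the starting material put in, highest first (delta / eta / alpha / theta)
2. amount of open intermediate at the outlet or at the end, in percent of the starting material put in, delta
3. amount of open intermediate at the outlet or at the end, in percent of the starting material put in, eta
4. amount of open intermediate at the outlet or at the end, in percent of the starting material put in, alpha
5. amount of open intermediate at the outlet or at the end, in percent of the starting material put in, theta

in all of them: partner 1.20 equiv; capture agent 0.110 M
- delta: starting material 0.11 M; reagent 1.10 equiv; time 6.0 min; everything together in a closed stirred flask, run for 6.0 min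
- eta: starting material 0.11 M; reagent 1.10 equiv; a single well-mixed tank run continuously and read at steady state, 6.0 min in it on average
- alpha: starting material 0.11 M (fed, over 3.00 min); reagent 1.10 equiv; time 6.0 min; all but starting material at the start; starting material goes in evenly over 3.00 min, the run ends at 6.0 min
- theta: starting material 0.11 M; reagent 1.10 equiv (fed, over 3.00 min); time 6.0 min; a stirred flask in which reagent is dosed at a steady rate over 3.00 min without added volume, worked up at 6.0 min

    starting material + reagent → open intermediate (k1 = 1.29 M⁻¹ min⁻¹)
    reagent + partner → second intermediate (k2 = 0.821 M⁻¹ min⁻¹)
    open intermediate + second intermediate → target (k3 = 1.48 M⁻¹ min⁻¹)
    2 open intermediate → homo product (k4 = 0.0960 M⁻¹ min⁻¹)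
    second intermediate + capture agent → trapped intermediate (k5 = 0.174 M⁻¹ min⁻¹)
    reagent + target ⇌ idle adduct, settled at all times (K6 = 5.95 M⁻¹)

- percentages count the starting material that a species holds: one homo product counts as two
- target is meant together with its idle adduct
- two of one species on the left: rate k times its square, two consumed each time
- the stated concentrations are those of everything mixed, before any reaction; amounts are the same in each set-up
- the feed brings no volume worth counting
- run time (delta): 6.0 min

I reckoned delta, the closed flask, by hand and took the other set-ups no further. Reagent is spent by starting material and by partner, and with both held at their charges its pseudo-first-order decay constant comes to 0.250 min⁻¹, which is a ceiling on its rate of fall, idle adduct set aside. Summing that falling reagent over 6.0 min gave a floor for the reagent dose, the natural logarithm of one over the fraction of starting material left, of 0.485, so, idle adduct still set aside, at least 38.4% of the charge had gone.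

For a ceiling I first held reagent at its charge, which gave a dose of 0.937. That dose put floors under starting material and partner, and these slowed the decay to 0.115 min⁻¹ and tightened the dose to 0.676. Open intermediate can hold no more than has gone, so it stood below 49.1%.

For its floor I let second intermediate build at its charged rate and added the homo product loss at that ceiling, which gave a logarithmic loss of 0.412 and a floor of 25.5%. The ceiling stood at about twice the floor, so I committed to their middle on the logarithmic scale, 35.4%.

The forecast gave delta > theta > alpha > eta, with 35% for delta, 32% for theta, 28% for alpha and 25% for eta, holding among its grounds that “dosing starting material lets second intermediate build up first and lowers open intermediate further”. Its delta lay inside my bracket, and I had no figure of my own for the other set-ups.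

The simulation gave delta > theta > alpha > eta, with 35.0% for delta, 32.3% for theta, 28.1% for alpha and 25.1% for eta. Delta ended with 59.0% of its starting material, a dose read at 0.528, between my two ends. The same floor summed to 2.5 min gave a dose of 0.290, so at least 25.2% gone, and delta read at that time held 74% of its starting material and 24.7% as open intermediate.

The constants are invented; the flask was simulated.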